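**Retrosynthetic overview**
1. The target is the cis-(1S,2S)-1-aryl-2,3-dimethyl-1,2-dihydronaphthalene. Its ring B (C1–C2–C3=C4–C4a–C8a) is a naphthalene ring to which Ar–H has been added across C1=C2.
2. Enabling feature: the sp3 pair C1(H)(Ar)/C2(H)(CH3) lies between benzene ring A and the C3=C4 styrene bond. If the C2 methyl is raised to carboxyl level (a chiral oxazoline), C1 becomes the β-carbon of an N=C–C2=C1 azadiene inside a flat naphthalene. The C8 methoxy group peri to C1 forces the incoming aryl group pseudoaxial.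
3. Key disconnection: C1–C(ipso) of the syringyl ring. It is made by dearomatising 1,4-addition of the aryllithium to the 2-naphthyloxazoline followed by anti protonation at C2, which sets both stereocentres and leaves C3=C4 in place.
4. Ring order: ring A and the pendant ring are bought, both as 4-bromo-2,6-dimethoxyphenol. Ring B is closed at C1–C8a by formylation/Friedel–Crafts cyclodehydration and then aromatised. The oxazoline ring is temporary.
5. Endgame: oxazoline → ester → CH2OH → CH3, then double desilylation.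

Key step: step 7

Remark: the SMILES is read as (1S,2S), with the C1 aryl and the C2 methyl cis. The target numbering (C1 = aryl-bearing carbon, C8 = methoxy carbon peri to it) is used for all bicyclic intermediates. Compounds 1, 3 and 9 are taken as commercial.

Step 1
Reactants: 1 4-bromo-2,6-dimethoxyphenol
Product: 2 (4-bromo-2,6-dimethoxyphenoxy)triisopropylsilane
Conditions: TIPSCl, imidazole, DMF, 40 °C
Reagents that add atoms: triisopropylsilyl chloride, CC(C)[Si](Cl)(C(C)C)C(C)C
Why: Imidazole-assisted silyl ether protection masks the acidic phenol with a group that should tolerate aryllithium, hydride, DDQ and moderate acid, and both copies leave together with fluoride at the end.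

Step 2
Reactants: 3 ethyl 3-methylbut-3-enoate; 2 (4-bromo-2,6-dimethoxyphenoxy)triisopropylsilane
Product: 5 ethyl 4-[3,5-dimethoxy-4-(triisopropylsilyloxy)phenyl]-3-methylbutanoate (racemic), via alkyl-9-BBN borane 4 (not isolated)
Conditions: 3, 9-BBN-H, THF, 0 °C → rt; then 2, PdCl2(dppf) (cat.), aq. K3PO4, THF/DMF, 60 °C
Reagents that add atoms: 9-borabicyclo[3.3.1]nonane, [H]B1C2CCCC1CCC2 (boron only in intermediate 4)
Why: Anti-Markovnikov hydroboration of the 1,1-disubstituted alkene followed by B-alkyl Suzuki–Miyaura coupling forms the C4–C4a bond directly at the saturated level without alkene isomers, and the racemic C3 centre is erased in step 4.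

Step 3
Reactants: 5 ethyl 4-[3,5-dimethoxy-4-(triisopropylsilyloxy)phenyl]-3-methylbutanoate
Product: 7 ethyl 6,8-dimethoxy-3-methyl-7-(triisopropylsilyloxy)-3,4-dihydronaphthalene-2-carboxylate (racemic), via sodium formyl-ester enolate 6 (not isolated)
Conditions: NaH, HCO2Et, EtOH (cat.), THF, 0 °C → rt; solvent switch to CH2Cl2, TFA, 0 °C → rt
Reagents that add atoms: ethyl formate, CCOC=O; sodium hydride, [Na+].[H-] (sodium only in intermediate 6)
Why: Crossed Claisen formylation followed by Friedel–Crafts cyclodehydration of the α-formyl ester is the classical entry to 3,4-dihydro-2-naphthoates, and here the two equivalent ring positions are each activated by one ortho and one para methoxy group, so that TFA should suffice and only one regioisomer is possible.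

Step 4
Reactants: 7 ethyl 6,8-dimethoxy-3-methyl-7-(triisopropylsilyloxy)-3,4-dihydronaphthalene-2-carboxylate
Product: 8 ethyl 6,8-dimethoxy-3-methyl-7-(triisopropylsilyloxy)naphthalene-2-carboxylate
Conditions: DDQ, toluene, 80 °C
Reagents that add atoms: none
Why: DDQ dehydrogenation starts with hydride abstraction from the electron-rich benzylic C4 and is driven by formation of the naphthalene.

Step 5
Reactants: 8 ethyl 6,8-dimethoxy-3-methyl-7-(triisopropylsilyloxy)naphthalene-2-carboxylate; 9 (S)-tert-leucinol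
Product: 10 N-[(2S)-1-hydroxy-3,3-dimethylbutan-2-yl]-6,8-dimethoxy-3-methyl-7-(triisopropylsilyloxy)naphthalene-2-carboxamide
Conditions: AlMe3, 9, toluene, 0 → 100 °C; Rochelle salt work-up
Reagents that add atoms: none
Why: Trimethylaluminium-mediated ester aminolysis delivers the aluminium amide to the ortho-substituted ester without hydroxide, which spares the aryl silyl ether and does not touch the stereocentre of 9.

Step 6
Reactants: 10 N-[(2S)-1-hydroxy-3,3-dimethylbutan-2-yl]-6,8-dimethoxy-3-methyl-7-(triisopropylsilyloxy)naphthalene-2-carboxamide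
Product: 12 (4S)-4-tert-butyl-2-[6,8-dimethoxy-3-methyl-7-(triisopropylsilyloxy)naphthalen-2-yl]-4,5-dihydro-1,3-oxazole, via amide mesylate 11 (not isolated)
Conditions: MsCl, Et3N (excess), CH2Cl2, 0 °C → reflux
Reagents that add atoms: methanesulfonyl chloride, CS(=O)(=O)Cl (atoms only in intermediate 11)
Why: O-Mesylation followed by 5-exo-tet displacement by the amide oxygen is the standard cyclodehydration to 2-oxazolines and occurs at the CH2 carbon, so the (S) centre is retained.

Step 7
Reactants: 2 (4-bromo-2,6-dimethoxyphenoxy)triisopropylsilane; 12 (4S)-4-tert-butyl-2-[6,8-dimethoxy-3-methyl-7-(triisopropylsilyloxy)naphthalen-2-yl]-4,5-dihydro-1,3-oxazole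
Product: 15 (4S)-4-tert-butyl-2-{(1S,2S)-1-[3,5-dimethoxy-4-(triisopropylsilyloxy)phenyl]-6,8-dimethoxy-3-methyl-7-(triisopropylsilyloxy)-1,2-dihydronaphthalen-2-yl}-4,5-dihydro-1,3-oxazole (aryl cis to oxazoline), via aryllithium 13 (not isolated), via lithium azaenolate 14 (not isolated)
Conditions: 2 (1.6 equiv), t-BuLi (3.2 equiv), THF, −78 °C; 12, −78 → −30 °C; TFA, THF, −78 °C
Reagents that add atoms: tert-butyllithium, [Li]C(C)(C)C (lithium only in intermediates 13 and 14)
Why: Aryllithium 13 binds to the oxazoline nitrogen (the C8 methoxy oxygen peri to C1 can complete the lithium pocket) and transfers its aryl group to C1, the β-carbon of the N=C–C2=C1 azadiene, which dearomatises ring B only and gives azaenolate 14, and C-protonation at C2 then gives 15. The closest known reaction type is the auxiliary-controlled conjugate addition of organolithiums to chiral naphthyloxazolines with electrophilic quench, which is established for aryllithiums and for alkoxy-substituted naphthalenes. No ring is closed: the aromatic sextet of ring B is broken and the C3=C4 bond is left conjugated with ring A exactly where the target has it. C1 is controlled by the (4S)-tert-butyl group, which in the reactive s-cis conformer (N towards C1, O towards the C3 methyl) covers one face, so that the N-bound aryllithium should deliver aryl to the opposite face and give 1S. C2 is controlled by C1, because peri strain with the C8 methoxy group and A(1,3) strain with the exocyclic C2=C bond hold the new aryl group pseudoaxial over one face of 14, so that the proton enters anti to it and the oxazoline ends up cis to the aryl group (2S), as in the kinetic protonation of 1-aryltetralin enolates. The step needs 1,4-addition instead of deprotonation of C3–CH3 or C1–H, attack at C1 instead of C3, and α- instead of γ-protonation; these are secured by the weakly basic, unhindered and precomplexed aryllithium, by the fact that attack at C3 would also break the sextet of ring A, by the twisted 7-OTIPS oxygen that donates little into C1, and by a fast irreversible quench at −78 °C.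

Step 8
Reactants: 15 (4S)-4-tert-butyl-2-{(1S,2S)-1-[3,5-dimethoxy-4-(triisopropylsilyloxy)phenyl]-6,8-dimethoxy-3-methyl-7-(triisopropylsilyloxy)-1,2-dihydronaphthalen-2-yl}-4,5-dihydro-1,3-oxazole
Product: 17 (2S)-2-acetamido-3,3-dimethylbutyl (1S,2S)-1-[3,5-dimethoxy-4-(triisopropylsilyloxy)phenyl]-6,8-dimethoxy-3-methyl-7-(triisopropylsilyloxy)-1,2-dihydronaphthalene-2-carboxylate, via amino ester trifluoroacetate salt 16 (not isolated)
Conditions: TFA, H2O, Na2SO4, THF, rt; then Ac2O, pyridine, CH2Cl2, 0 °C → rt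
Reagents that add atoms: water, O; acetic anhydride, CC(=O)OC(C)=O; trifluoroacetic acid, OC(=O)C(F)(F)F (only in salt 16)
Why: Acid hydrolysis of the oxazoline (water adds to the protonated C=N and the ring opens at C–N to the ammonium ester) followed by N-acetylation, which blocks O→N acyl migration, is the standard non-basic unmasking of this auxiliary, so the allylic C2–H meets no base stronger than pyridine and both ring stereocentres should be kept.

Step 9
Reactants: 17 (2S)-2-acetamido-3,3-dimethylbutyl (1S,2S)-1-[3,5-dimethoxy-4-(triisopropylsilyloxy)phenyl]-6,8-dimethoxy-3-methyl-7-(triisopropylsilyloxy)-1,2-dihydronaphthalene-2-carboxylate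
Product: 18 {(1S,2S)-1-[3,5-dimethoxy-4-(triisopropylsilyloxy)phenyl]-6,8-dimethoxy-3-methyl-7-(triisopropylsilyloxy)-1,2-dihydronaphthalen-2-yl}methanol
Conditions: DIBAL-H (excess), CH2Cl2, −78 → −20 °C; Rochelle salt
Reagents that add atoms: none
Why: Ester reduction with the Lewis-acidic, weakly basic DIBAL-H passes the aldehyde level only as an aluminium hemiacetal that is reduced further as it collapses, so C2 should not epimerise and the auxiliary leaves as its N-acetyl amino alcohol.

Step 10
Reactants: 18 {(1S,2S)-1-[3,5-dimethoxy-4-(triisopropylsilyloxy)phenyl]-6,8-dimethoxy-3-methyl-7-(triisopropylsilyloxy)-1,2-dihydronaphthalen-2-yl}methanol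
Product: 19 {(1S,2S)-1-[3,5-dimethoxy-4-(triisopropylsilyloxy)phenyl]-6,8-dimethoxy-3-methyl-7-(triisopropylsilyloxy)-1,2-dihydronaphthalen-2-yl}methyl methanesulfonate
Conditions: MsCl, Et3N, CH2Cl2, −20 → 0 °C
Reagents that add atoms: methanesulfonyl chloride, CS(=O)(=O)Cl
Why: Sulfonylation of the only free hydroxyl group activates the primary carbon without touching a stereocentre.

Step 11
Reactants: 19 {(1S,2S)-1-[3,5-dimethoxy-4-(triisopropylsilyloxy)phenyl]-6,8-dimethoxy-3-methyl-7-(triisopropylsilyloxy)-1,2-dihydronaphthalen-2-yl}methyl methanesulfonate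
Product: 20 bis(triisopropylsilyl) ether of the target, (1S,2S)-1-[3,5-dimethoxy-4-(triisopropylsilyloxy)phenyl]-6,8-dimethoxy-2,3-dimethyl-7-(triisopropylsilyloxy)-1,2-dihydronaphthalene
Conditions: LiEt3BH, THF, 0 °C → rt
Reagents that add atoms: none
Why: SN2 displacement of the primary mesylate by lithium triethylborohydride, the most nucleophilic common hydride, turns CH2OMs into the C2 methyl group without involving C2, the alkene or the silyl ethers.

Step 12
Reactants: 20 bis(triisopropylsilyl) ether of the target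
Product: 21 (1S,2S)-1-(4-hydroxy-3,5-dimethoxyphenyl)-6,8-dimethoxy-2,3-dimethyl-1,2-dihydronaphthalen-7-ol (target)
Conditions: TBAF, AcOH, degassed THF, 0 °C
Reagents that add atoms: none
Why: Buffered fluoride desilylation frees both phenols under nearly neutral, non-oxidising conditions that leave the acid-, base- and air-sensitive cis-dihydronaphthalene untouched.

**Compound list**
1 | 4-bromo-2,6-dimethoxyphenol | COc1cc(Br)cc(OC)c1O | starting material
2 | (4-bromo-2,6-dimethoxyphenoxy)triisopropylsilane | COc1cc(Br)cc(OC)c1O[Si](C(C)C)(C(C)C)C(C)C | intermediate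
3 | ethyl 3-methylbut-3-enoate | C=C(C)CC(=O)OCC | starting material
4 | ethyl 4-(9-borabicyclo[3.3.1]nonan-9-yl)-3-methylbutanoate | CCOC(=O)CC(C)CB1C2CCCC1CCC2 | intermediate
5 | ethyl 4-[3,5-dimethoxy-4-(triisopropylsilyloxy)phenyl]-3-methylbutanoate (racemic) | CCOC(=O)CC(C)Cc1cc(OC)c(O[Si](C(C)C)(C(C)C)C(C)C)c(OC)c1 | intermediate
6 | sodium enolate of ethyl 2-formyl-3-methyl-4-[3,5-dimethoxy-4-(triisopropylsilyloxy)phenyl]butanoate | CCOC(=O)C(=C[O-])C(C)Cc1cc(OC)c(O[Si](C(C)C)(C(C)C)C(C)C)c(OC)c1.[Na+] | intermediate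
7 | ethyl 6,8-dimethoxy-3-methyl-7-(triisopropylsilyloxy)-3,4-dihydronaphthalene-2-carboxylate (racemic) | CCOC(=O)C1=Cc2c(OC)c(O[Si](C(C)C)(C(C)C)C(C)C)c(OC)cc2CC1C | intermediate
8 | ethyl 6,8-dimethoxy-3-methyl-7-(triisopropylsilyloxy)naphthalene-2-carboxylate | CCOC(=O)c1cc2c(OC)c(O[Si](C(C)C)(C(C)C)C(C)C)c(OC)cc2cc1C | intermediate
9 | (S)-tert-leucinol | CC(C)(C)[C@H](N)CO | starting material
10 | N-[(2S)-1-hydroxy-3,3-dimethylbutan-2-yl]-6,8-dimethoxy-3-methyl-7-(triisopropylsilyloxy)naphthalene-2-carboxamide | COc1cc2cc(C)c(C(=O)N[C@H](CO)C(C)(C)C)cc2c(OC)c1O[Si](C(C)C)(C(C)C)C(C)C | intermediate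
11 | O-mesylate of amide 10 | COc1cc2cc(C)c(C(=O)N[C@H](COS(C)(=O)=O)C(C)(C)C)cc2c(OC)c1O[Si](C(C)C)(C(C)C)C(C)C | intermediate
12 | (4S)-4-tert-butyl-2-[6,8-dimethoxy-3-methyl-7-(triisopropylsilyloxy)naphthalen-2-yl]-4,5-dihydro-1,3-oxazole | COc1cc2cc(C)c(C3=N[C@H](CO3)C(C)(C)C)cc2c(OC)c1O[Si](C(C)C)(C(C)C)C(C)C | intermediate
13 | [3,5-dimethoxy-4-(triisopropylsilyloxy)phenyl]lithium | [Li]c1cc(OC)c(O[Si](C(C)C)(C(C)C)C(C)C)c(OC)c1 | intermediate
14 | lithium azaenolate from addition of 13 to C1 of 12 | COc1cc([C@H]2c3c(cc(OC)c(O[Si](C(C)C)(C(C)C)C(C)C)c3OC)C=C(C)C2=C4OC[C@H](C(C)(C)C)N4[Li])cc(OC)c1O[Si](C(C)C)(C(C)C)C(C)C | intermediate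
15 | (4S)-4-tert-butyl-2-{(1S,2S)-1-[3,5-dimethoxy-4-(triisopropylsilyloxy)phenyl]-6,8-dimethoxy-3-methyl-7-(triisopropylsilyloxy)-1,2-dihydronaphthalen-2-yl}-4,5-dihydro-1,3-oxazole | COc1cc([C@H]2c3c(cc(OC)c(O[Si](C(C)C)(C(C)C)C(C)C)c3OC)C=C(C)[C@H]2C4=N[C@H](CO4)C(C)(C)C)cc(OC)c1O[Si](C(C)C)(C(C)C)C(C)C | intermediate
16 | (2S)-2-ammonio-3,3-dimethylbutyl (1S,2S)-ester, trifluoroacetate salt | COc1cc([C@H]2c3c(cc(OC)c(O[Si](C(C)C)(C(C)C)C(C)C)c3OC)C=C(C)[C@H]2C(=O)OC[C@@H]([NH3+])C(C)(C)C)cc(OC)c1O[Si](C(C)C)(C(C)C)C(C)C.[O-]C(=O)C(F)(F)F | intermediate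
17 | (2S)-2-acetamido-3,3-dimethylbutyl (1S,2S)-1-[3,5-dimethoxy-4-(triisopropylsilyloxy)phenyl]-6,8-dimethoxy-3-methyl-7-(triisopropylsilyloxy)-1,2-dihydronaphthalene-2-carboxylate | COc1cc([C@H]2c3c(cc(OC)c(O[Si](C(C)C)(C(C)C)C(C)C)c3OC)C=C(C)[C@H]2C(=O)OC[C@@H](NC(C)=O)C(C)(C)C)cc(OC)c1O[Si](C(C)C)(C(C)C)C(C)C | intermediate
18 | {(1S,2S)-1-[3,5-dimethoxy-4-(triisopropylsilyloxy)phenyl]-6,8-dimethoxy-3-methyl-7-(triisopropylsilyloxy)-1,2-dihydronaphthalen-2-yl}methanol | COc1cc([C@H]2c3c(cc(OC)c(O[Si](C(C)C)(C(C)C)C(C)C)c3OC)C=C(C)[C@H]2CO)cc(OC)c1O[Si](C(C)C)(C(C)C)C(C)C | intermediate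
19 | methanesulfonate of 18 | COc1cc([C@H]2c3c(cc(OC)c(O[Si](C(C)C)(C(C)C)C(C)C)c3OC)C=C(C)[C@H]2COS(C)(=O)=O)cc(OC)c1O[Si](C(C)C)(C(C)C)C(C)C | intermediate
20 | (1S,2S)-1-[3,5-dimethoxy-4-(triisopropylsilyloxy)phenyl]-6,8-dimethoxy-2,3-dimethyl-7-(triisopropylsilyloxy)-1,2-dihydronaphthalene | COc1cc([C@H]2c3c(cc(OC)c(O[Si](C(C)C)(C(C)C)C(C)C)c3OC)C=C(C)[C@H]2C)cc(OC)c1O[Si](C(C)C)(C(C)C)C(C)C | intermediate
21 | (1S,2S)-1-(4-hydroxy-3,5-dimethoxyphenyl)-6,8-dimethoxy-2,3-dimethyl-1,2-dihydronaphthalen-7-ol | COc1cc([C@H]2c3c(cc(OC)c(O)c3OC)C=C(C)[C@H]2C)cc(OC)c1O | target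

**Totals**
Total step count: 12. Longest linear sequence: 12 steps (1 → 21). Bromide 2 enters twice, in step 2 as ring A and in step 7 as the pendant ring.

**Steps most likely to fail**

Step 7. Proton transfer from the C3 methyl group (lateral lithiation) or from C1–H to the aryllithium may outrun 1,4-addition. The oxazoline, twisted by the neighbouring methyl group, may also transmit its chirality poorly.
- The fallback replaces auxiliary control by external-ligand control on a faster acceptor. It sets out from 8.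
- Me3SnOH cleavage gives the naphthoic acid F1, oxalyl chloride gives the acid chloride F2, and lithium 2,6-di-tert-butyl-4-methoxyphenoxide gives the hindered aryl ester F3.
- Aryllithium 13 is precomplexed in toluene at −78 °C with the C2-symmetric chiral diether 1,2-dimethoxy-1,2-diphenylethane, in the antipode matched to the 1S sense. It adds to C1 of this more electrophilic, carbonyl-shielded ester to give the lithium enolate F4.
- The same anti protonation gives the cis ester F5, and LiAlH4 reduction comes back to the route at 18. Steps 8 and 9 fall away.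

Step 8. Enolisation of the protonated oxazoline or of the β,γ-unsaturated ester may erode the cis C1/C2 relationship, and O→N acyl migration may set in before acetylation.
- The fallback re-sets C2 instead of preserving it. It sets out from 17 of eroded cis purity.
- LDA (2.2 equiv; the first equivalent takes the acetamide N–H) in THF at −78 °C gives the dilithiated dienolate F6.
- Kinetic protonation of F6 with a bulky acid (2,6-di-tert-butylphenol) should again occur anti to the pseudoaxial aryl group. The fallback comes back to the route at 17.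

Step 11. The hydride may act as a base, giving E2 loss of the mesylate across C2–H followed by aromatisation, or the homoallylic C3=C4 bond may participate in ionisation.
- The fallback is a neutral reductive Mitsunobu deoxygenation. It sets out from 18.
- PPh3, DEAD and 2-nitrobenzenesulfonylhydrazide at −30 °C give the N-alkyl sulfonylhydrazine F7.
- On warming, F7 loses sulfinic acid to give the monoalkyl diazene F8, and loss of dinitrogen comes back to the route at 20. Step 10 falls away.

**Further compounds**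
F1 | step 7 | 6,8-dimethoxy-3-methyl-7-(triisopropylsilyloxy)naphthalene-2-carboxylic acid | COc1cc2cc(C)c(C(=O)O)cc2c(OC)c1O[Si](C(C)C)(C(C)C)C(C)C
F2 | step 7 | 6,8-dimethoxy-3-methyl-7-(triisopropylsilyloxy)naphthalene-2-carbonyl chloride | COc1cc2cc(C)c(C(=O)Cl)cc2c(OC)c1O[Si](C(C)C)(C(C)C)C(C)C
F3 | step 7 | 2,6-di-tert-butyl-4-methoxyphenyl 6,8-dimethoxy-3-methyl-7-(triisopropylsilyloxy)naphthalene-2-carboxylate | COc1cc(C(C)(C)C)c(OC(=O)c2cc3c(OC)c(O[Si](C(C)C)(C(C)C)C(C)C)c(OC)cc3cc2C)c(C(C)(C)C)c1
F4 | step 7 | lithium enolate from addition of 13 to C1 of F3 | COc1cc([C@H]2c3c(cc(OC)c(O[Si](C(C)C)(C(C)C)C(C)C)c3OC)C=C(C)C2=C(O[Li])Oc4c(C(C)(C)C)cc(OC)cc4C(C)(C)C)cc(OC)c1O[Si](C(C)C)(C(C)C)C(C)C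
F5 | step 7 | 2,6-di-tert-butyl-4-methoxyphenyl (1S,2S)-1-[3,5-dimethoxy-4-(triisopropylsilyloxy)phenyl]-6,8-dimethoxy-3-methyl-7-(triisopropylsilyloxy)-1,2-dihydronaphthalene-2-carboxylate | COc1cc([C@H]2c3c(cc(OC)c(O[Si](C(C)C)(C(C)C)C(C)C)c3OC)C=C(C)[C@H]2C(=O)Oc4c(C(C)(C)C)cc(OC)cc4C(C)(C)C)cc(OC)c1O[Si](C(C)C)(C(C)C)C(C)C
F6 | step 8 | dilithiated dienolate of 17 | COc1cc([C@H]2c3c(cc(OC)c(O[Si](C(C)C)(C(C)C)C(C)C)c3OC)C=C(C)C2=C(O[Li])OC[C@@H](N([Li])C(C)=O)C(C)(C)C)cc(OC)c1O[Si](C(C)C)(C(C)C)C(C)C
F7 | step 11 | N-alkyl-N-(2-nitrobenzenesulfonyl)hydrazine from 18 | COc1cc([C@H]2c3c(cc(OC)c(O[Si](C(C)C)(C(C)C)C(C)C)c3OC)C=C(C)[C@H]2CN(N)S(=O)(=O)c4ccccc4[N+](=O)[O-])cc(OC)c1O[Si](C(C)C)(C(C)C)C(C)C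
F8 | step 11 | monoalkyl diazene from F7 | COc1cc([C@H]2c3c(cc(OC)c(O[Si](C(C)C)(C(C)C)C(C)C)c3OC)C=C(C)[C@H]2CN=N)cc(OC)c1O[Si](C(C)C)(C(C)C)C(C)C
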